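**Retrosynthetic overview**
- The Z-enal is made last, by MnO2 oxidation of a Z-allylic alcohol that comes from Lindlar reduction of the Sonogashira product of a C5 aryl bromide with propargyl alcohol. The 4-hydroxybenzoate is attached before that by a phenol-tolerant Mitsunobu esterification of the C3 hydroxymethyl group.
- The hydroxymethyl group comes from a methyl trans-2-aryl-2,3-dihydrobenzofuran-3-carboxylate; the LiAlH4 reduction also removes the only protecting group (a pivalate on ring B).
- That ester comes from a (2S)-flavanone by oxidative ring contraction. Enabling feature: the chain C3a–C3–CH2O of the target is the 1,2-shifted image of the C4a–C4(=O)–C3 unit of a chroman-4-one, and O1–C2(aryl) is common to both. Moving ring A from the carbonyl carbon to C3 forms the C3a–C3 bond, contracts ring C from pyranone to dihydrofuran, and leaves the old carbonyl carbon as the ester.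
- The flavanone comes from a 6-bromo-8-methoxychromone and an arylboronic acid by catalytic asymmetric conjugate addition, which sets C2; the chromone comes from 2'-hydroxy-3'-methoxyacetophenone.
- Ring order: both benzene rings are bought; the pyranone ring is formed in step 2 and contracted to the dihydrofuran ring in step 5.

Key step: step 5

Assumption: the (R) antipode of the PyOx ligand is taken to give the 2S flavanone by the facial model of this catalyst; if the sense proves opposite, the (S) ligand is used and nothing else changes.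

**Route**

Step 1
Reactants: 1 1-(2-hydroxy-3-methoxyphenyl)ethan-1-one
Product: 2 1-(5-bromo-2-hydroxy-3-methoxyphenyl)ethan-1-one
Conditions: NBS (1.05 equiv), MeCN, 0 °C to rt
Reagents that add atoms: N-bromosuccinimide, BrN1C(=O)CCC1=O
Why: Electrophilic aromatic bromination goes to the only free position para to the phenol (also meta to the acetyl group), so a single regioisomer is expected.

Step 2
Reactants: 2 1-(5-bromo-2-hydroxy-3-methoxyphenyl)ethan-1-one
Product: 4 6-bromo-8-methoxy-4H-chromen-4-one, via enaminone 3 (not isolated)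
Conditions: Me2NCH(OMe)2, toluene, 100 °C; evaporate; then conc. HCl, CH2Cl2, rt
Reagents that add atoms: N,N-dimethylformamide dimethyl acetal, COC(OC)N(C)C
Why: Condensation of the methyl ketone with the amide acetal gives the enaminone, and acid then drives conjugate addition of the phenol with loss of dimethylamine, the standard enaminone route to 3-unsubstituted chromones.

Step 3
Reactants: 5 (4-hydroxy-3-methoxyphenyl)boronic acid
Product: 6 [4-(2,2-dimethylpropanoyloxy)-3-methoxyphenyl]boronic acid
Conditions: t-BuCOCl, Et3N, THF, 0 °C to rt; dilute aq. HCl work-up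
Reagents that add atoms: pivaloyl chloride, CC(C)(C)C(Cl)=O
Why: Schotten–Baumann-type O-acylation of the phenol (boron-bound acyl groups are hydrolysed in the work-up) installs an acid-stable, electron-withdrawing ester that tempers ring B for step 5 and is removed without an extra step in step 6.

Step 4
Reactants: 4 6-bromo-8-methoxy-4H-chromen-4-one; 6 [4-(2,2-dimethylpropanoyloxy)-3-methoxyphenyl]boronic acid
Product: 7 4-[(2S)-6-bromo-8-methoxy-4-oxo-3,4-dihydro-2H-chromen-2-yl]-2-methoxyphenyl 2,2-dimethylpropanoate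
Conditions: Pd(OCOCF3)2 (5 mol %), (R)-t-BuPyOx (6 mol %), NH4PF6 (30 mol %), H2O (5 equiv), ClCH2CH2Cl, 60 °C
Reagents that add atoms: none
Why: In this palladium-catalysed asymmetric conjugate addition of an arylboronic acid to a chromone, the aryl group is transferred to a cationic divalent palladium–PyOx complex, the ligand selects the enantioface of the C2=C3 bond during insertion (setting C2 as S), and protonolysis of the palladium enolate releases the flavanone, the C–Br bond being safe because no zerovalent palladium is involved.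

Step 5
Reactants: 7 4-[(2S)-6-bromo-8-methoxy-4-oxo-3,4-dihydro-2H-chromen-2-yl]-2-methoxyphenyl 2,2-dimethylpropanoate
Product: 11 methyl (2S,3S)-5-bromo-2-[4-(2,2-dimethylpropanoyloxy)-3-methoxyphenyl]-7-methoxy-2,3-dihydro-1-benzofuran-3-carboxylate (trans ester), via enol ether 8 (not isolated), via trans iodanyl ketal 9 (not isolated), via orthoester 10 (not isolated)
Conditions: PhI(OAc)2 (1.2 equiv), HC(OMe)3 (solvent), conc. H2SO4 (0.5 equiv), rt; then H2O, NaHCO3
Reagents that add atoms: trimethyl orthoformate, COC(OC)OC; water, O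
Why: H2SO4 and HC(OMe)3 turn ketone 7 into enol ether 8, electrophilic trivalent iodine adds to C3 on the face anti to the C2 aryl group while methanol caps C4 to give the trans iodanyl ketal 9, and with the equatorial C3–I bond antiperiplanar to the C4–C4a ring bond ring A shifts from C4 to C3 as iodobenzene departs, the dimethoxycarbenium ion left at the old carbonyl carbon being trapped as orthoester 10 and hydrolysed to ester 11 on work-up. The closest known reaction type is this same oxidative ring contraction of flavanones to methyl trans-2-aryl-2,3-dihydrobenzofuran-3-carboxylates by aryl-λ3-iodane diacetates in trimethyl orthoformate, a cyclic relative of the α-haloketal-to-arylacetate 1,2-aryl shift. The dihydrofuran ring (O1–C2–C3–C3a–C7a) is closed by a 1,2-aryl shift through a spiro phenonium bridge, a 3-exo-tet attack of the ipso carbon on C3 followed by cleavage of its old bond to C4, that is a six-to-five contraction of ring C. C3 is the only new stereocentre and is set by C2, since anti addition of iodine and inversion at C3 during the shift place the ester carbon trans to the aryl group (3S), which is also the thermodynamic epimer, and C2 is carried through because none of its bonds is broken. The step needs ring A to migrate in preference to ring B (isoflavone pathway), to dehydrogenation (flavone pathway) and to ionisation of the benzylic C2–O bond (racemisation); the ring oxygen ortho to the migrating carbon stabilises the phenonium ion, the pivalate on the para oxygen of ring B lowers both the migratory aptitude of that ring and the stability of a C2 cation, and the bromine, meta to the migrating carbon, should stay inert.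

Step 6
Reactants: 11 methyl (2S,3S)-5-bromo-2-[4-(2,2-dimethylpropanoyloxy)-3-methoxyphenyl]-7-methoxy-2,3-dihydro-1-benzofuran-3-carboxylate
Product: 12 4-[(2S,3R)-5-bromo-3-(hydroxymethyl)-7-methoxy-2,3-dihydro-1-benzofuran-2-yl]-2-methoxyphenol
Conditions: LiAlH4 (excess), THF, −20 to 0 °C; aq. potassium sodium tartrate work-up
Reagents that add atoms: none
Why: Hydride reduction of the methyl ester to the primary alcohol with concurrent reductive cleavage of the aryl pivalate should leave the aryl bromide and both stereocentres untouched at 0 °C, and C3 is no longer epimerisable afterwards (its descriptor changes to R by priority only).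

Step 7
Reactants: 12 4-[(2S,3R)-5-bromo-3-(hydroxymethyl)-7-methoxy-2,3-dihydro-1-benzofuran-2-yl]-2-methoxyphenol; 13 4-hydroxybenzoic acid
Product: 14 [(2S,3R)-5-bromo-2-(4-hydroxy-3-methoxyphenyl)-7-methoxy-2,3-dihydro-1-benzofuran-3-yl]methyl 4-hydroxybenzoate
Conditions: PPh3, i-PrO2CN=NCO2i-Pr, THF, 0 °C to rt
Reagents that add atoms: none
Why: The Mitsunobu esterification is chemoselective because the carboxylic acid, far more acidic than either phenol, is the pronucleophile and the primary alcohol is the only hydroxyl activated as an alkoxyphosphonium ion, and the carbinol carbon is a CH2 group so no stereocentre is touched.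

Step 8
Reactants: 14 [(2S,3R)-5-bromo-2-(4-hydroxy-3-methoxyphenyl)-7-methoxy-2,3-dihydro-1-benzofuran-3-yl]methyl 4-hydroxybenzoate; 15 prop-2-yn-1-ol
Product: 16 [(2S,3R)-2-(4-hydroxy-3-methoxyphenyl)-5-(3-hydroxyprop-1-yn-1-yl)-7-methoxy-2,3-dihydro-1-benzofuran-3-yl]methyl 4-hydroxybenzoate
Conditions: PdCl2(PhCN)2 (3 mol %), [HP(t-Bu)3]BF4 (6 mol %), CuI (2 mol %), i-Pr2NH, 1,4-dioxane, rt, degassed
Reagents that add atoms: none
Why: A Sonogashira coupling with a bulky electron-rich phosphine allows oxidative addition of the electron-rich aryl bromide at room temperature, and the free phenols and the benzoate ester tolerate the secondary amine base.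

Step 9
Reactants: 16 [(2S,3R)-2-(4-hydroxy-3-methoxyphenyl)-5-(3-hydroxyprop-1-yn-1-yl)-7-methoxy-2,3-dihydro-1-benzofuran-3-yl]methyl 4-hydroxybenzoate
Product: 17 [(2S,3R)-2-(4-hydroxy-3-methoxyphenyl)-5-[(1Z)-3-hydroxyprop-1-en-1-yl]-7-methoxy-2,3-dihydro-1-benzofuran-3-yl]methyl 4-hydroxybenzoate
Conditions: H2 (1 atm), Lindlar catalyst (Pd on CaCO3 poisoned with Pb(OAc)2), quinoline, EtOAc, rt, dark
Reagents that add atoms: none
Why: Lindlar semihydrogenation delivers H2 syn to the alkyne on the poisoned palladium surface to give the Z alkene, with quinoline suppressing over-reduction and the benzylic C–O bonds not being cleaved on this catalyst.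

Step 10
Reactants: 17 [(2S,3R)-2-(4-hydroxy-3-methoxyphenyl)-5-[(1Z)-3-hydroxyprop-1-en-1-yl]-7-methoxy-2,3-dihydro-1-benzofuran-3-yl]methyl 4-hydroxybenzoate
Product: 18 [(2S,3R)-2-(4-hydroxy-3-methoxyphenyl)-7-methoxy-5-[(1Z)-3-oxoprop-1-en-1-yl]-2,3-dihydro-1-benzofuran-3-yl]methyl 4-hydroxybenzoate
Conditions: activated MnO2 (excess), EtOAc, 0 °C to rt, dark, short contact time
Reagents that add atoms: none
Why: MnO2 oxidises the cinnamyl-type allylic alcohol (the only aliphatic hydroxyl left) on a neutral surface, the phenols are expected to survive short exposure, and the aprotic, acid-free, dark conditions should preserve the Z geometry of the push-pull enal.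

**Compound list**

1 | 1-(2-hydroxy-3-methoxyphenyl)ethan-1-one | CC(=O)c1cccc(OC)c1O | starting material
2 | 1-(5-bromo-2-hydroxy-3-methoxyphenyl)ethan-1-one | CC(=O)c1cc(Br)cc(OC)c1O | intermediate
3 | (2E)-1-(5-bromo-2-hydroxy-3-methoxyphenyl)-3-(dimethylamino)prop-2-en-1-one | CN(C)/C=C/C(=O)c1cc(Br)cc(OC)c1O | intermediate
4 | 6-bromo-8-methoxy-4H-chromen-4-one | O=C1C=COc2c(OC)cc(Br)cc12 | intermediate
5 | (4-hydroxy-3-methoxyphenyl)boronic acid | COc1cc(B(O)O)ccc1O | starting material
6 | [4-(2,2-dimethylpropanoyloxy)-3-methoxyphenyl]boronic acid | COc1cc(B(O)O)ccc1OC(=O)C(C)(C)C | intermediate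
7 | 4-[(2S)-6-bromo-8-methoxy-4-oxo-3,4-dihydro-2H-chromen-2-yl]-2-methoxyphenyl 2,2-dimethylpropanoate | COc1cc([C@H]2Oc3c(OC)cc(Br)cc3C(=O)C2)ccc1OC(=O)C(C)(C)C | intermediate
8 | 4-[(2S)-6-bromo-4,8-dimethoxy-2H-chromen-2-yl]-2-methoxyphenyl 2,2-dimethylpropanoate | COc1cc([C@H]2Oc3c(OC)cc(Br)cc3C(OC)=C2)ccc1OC(=O)C(C)(C)C | intermediate
9 | 4-[(2R,3R)-3-[acetoxy(phenyl)-λ3-iodanyl]-6-bromo-4,4,8-trimethoxy-3,4-dihydro-2H-chromen-2-yl]-2-methoxyphenyl 2,2-dimethylpropanoate (2,3-trans; C2 unchanged in space, its descriptor changes because iodine raises the rank of C3) | COc1cc([C@H]2Oc3c(OC)cc(Br)cc3C(OC)(OC)[C@@H]2[I](OC(C)=O)c2ccccc2)ccc1OC(=O)C(C)(C)C | intermediate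
10 | 4-[(2S,3S)-5-bromo-7-methoxy-3-(trimethoxymethyl)-2,3-dihydro-1-benzofuran-2-yl]-2-methoxyphenyl 2,2-dimethylpropanoate | COc1cc([C@H]2Oc3c(OC)cc(Br)cc3[C@@H]2C(OC)(OC)OC)ccc1OC(=O)C(C)(C)C | intermediate
11 | methyl (2S,3S)-5-bromo-2-[4-(2,2-dimethylpropanoyloxy)-3-methoxyphenyl]-7-methoxy-2,3-dihydro-1-benzofuran-3-carboxylate (trans) | COc1cc([C@H]2Oc3c(OC)cc(Br)cc3[C@@H]2C(=O)OC)ccc1OC(=O)C(C)(C)C | intermediate
12 | 4-[(2S,3R)-5-bromo-3-(hydroxymethyl)-7-methoxy-2,3-dihydro-1-benzofuran-2-yl]-2-methoxyphenol | COc1cc([C@H]2Oc3c(OC)cc(Br)cc3[C@@H]2CO)ccc1O | intermediate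
13 | 4-hydroxybenzoic acid | OC(=O)c1ccc(O)cc1 | starting material
14 | [(2S,3R)-5-bromo-2-(4-hydroxy-3-methoxyphenyl)-7-methoxy-2,3-dihydro-1-benzofuran-3-yl]methyl 4-hydroxybenzoate | COc1cc([C@H]2Oc3c(OC)cc(Br)cc3[C@@H]2COC(=O)c2ccc(O)cc2)ccc1O | intermediate
15 | prop-2-yn-1-ol | OCC#C | starting material
16 | [(2S,3R)-2-(4-hydroxy-3-methoxyphenyl)-5-(3-hydroxyprop-1-yn-1-yl)-7-methoxy-2,3-dihydro-1-benzofuran-3-yl]methyl 4-hydroxybenzoate | COc1cc([C@H]2Oc3c(OC)cc(C#CCO)cc3[C@@H]2COC(=O)c2ccc(O)cc2)ccc1O | intermediate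
17 | [(2S,3R)-2-(4-hydroxy-3-methoxyphenyl)-5-[(1Z)-3-hydroxyprop-1-en-1-yl]-7-methoxy-2,3-dihydro-1-benzofuran-3-yl]methyl 4-hydroxybenzoate | COc1cc([C@H]2Oc3c(OC)cc(/C=C\CO)cc3[C@@H]2COC(=O)c2ccc(O)cc2)ccc1O | intermediate
18 | [(2S,3R)-2-(4-hydroxy-3-methoxyphenyl)-7-methoxy-5-[(1Z)-3-oxoprop-1-en-1-yl]-2,3-dihydro-1-benzofuran-3-yl]methyl 4-hydroxybenzoate | COc1cc([C@H]2Oc3c(OC)cc(/C=C\C=O)cc3[C@@H]2COC(=O)c2ccc(O)cc2)ccc1O | target

**Step count and risks**

Total step count: 10. Longest linear sequence: 9 steps (steps 1, 2, 4, 5, 6, 7, 8, 9 and 10 from compound 1); step 3 is a one-step side branch.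

Steps most likely to fail:

Step 5. The iodanyl ketal may be diverted into migration of ring B, dehydrogenation or capture of C3 by solvent, and acid-induced reversible opening of the C2–O bond may erode the C2 configuration. The fallback sets out from 7 and comes back at 11, replacing the cationic shift by a carbene-type ring contraction. The lithium enolate of 7 (LiN(SiMe3)2, THF, −78 °C) is acylated with 2,2,2-trifluoroethyl trifluoroacetate to the 3-trifluoroacetyl flavanone F1, which is not isolated. Methanesulfonyl azide and Et3N in MeCN (detrifluoroacetylative diazo transfer) convert it into the 3-diazoflavanone F2. Irradiation of F2 (λ > 300 nm, MeOH, rt) should trigger a Wolff rearrangement in which ring A again moves from C4 to C3, and methanol adds to the ring-contracted ketene. Protonation of the resulting ester enol from the face away from the C2 aryl group is expected to favour the cis ester F3, which is equilibrated to the trans ester 11 with catalytic DBU in toluene at rt.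

Step 7. Competing O-alkylation of a phenol, or sluggish activation of the β-branched primary alcohol, may lower the chemoselectivity of the esterification. The fallback sets out from 12 and comes back at 14, using temporary phenol protection. Phenol-selective O-allylation (allyl bromide, K2CO3, acetone, rt) gives the allyl ether F4. Steglich esterification with commercial 4-(allyloxy)benzoic acid (EDC·HCl, DMAP, CH2Cl2, rt) gives the bis(allyl ether) ester F5. Pd(PPh3)4 (cat.) with morpholine in THF at rt then removes both allyl groups to give 14.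

Step 10. Z-to-E isomerisation of the push-pull enal and oxidative degradation of the free guaiacyl phenol on the oxidant surface may occur. The fallback sets out from 14 and comes back at 18, separating the oxidation from the free phenols. Silylation of both phenols (t-BuMe2SiCl, imidazole, DMF, rt) gives the bis(silyl ether) F6. Sonogashira coupling with 15 under the conditions of step 8 gives the alkynol F7, and Lindlar semihydrogenation as in step 9 gives the Z-allylic alcohol F8. Buffered Dess–Martin oxidation (DMP, NaHCO3, CH2Cl2, 0 °C) gives the Z-enal F9. Bu4NF buffered with AcOH (THF, 0 °C) then frees both phenols to give 18.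

Further compounds
F1 | step 5 | 4-[(2S)-6-bromo-8-methoxy-4-oxo-3-(trifluoroacetyl)-3,4-dihydro-2H-chromen-2-yl]-2-methoxyphenyl 2,2-dimethylpropanoate (C3 epimers, largely enolised, not isolated) | COc1cc([C@H]2Oc3c(OC)cc(Br)cc3C(=O)C2C(=O)C(F)(F)F)ccc1OC(=O)C(C)(C)C
F2 | step 5 | 4-[(2R)-6-bromo-3-diazo-8-methoxy-4-oxo-3,4-dihydro-2H-chromen-2-yl]-2-methoxyphenyl 2,2-dimethylpropanoate (C2 unchanged in space, descriptor changes by priority) | COc1cc([C@H]2Oc3c(OC)cc(Br)cc3C(=O)C2=[N+]=[N-])ccc1OC(=O)C(C)(C)C
F3 | step 5 | methyl (2S,3R)-5-bromo-2-[4-(2,2-dimethylpropanoyloxy)-3-methoxyphenyl]-7-methoxy-2,3-dihydro-1-benzofuran-3-carboxylate (cis ester) | COc1cc([C@H]2Oc3c(OC)cc(Br)cc3[C@H]2C(=O)OC)ccc1OC(=O)C(C)(C)C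
F4 | step 7 | [(2S,3R)-5-bromo-7-methoxy-2-[3-methoxy-4-(prop-2-en-1-yloxy)phenyl]-2,3-dihydro-1-benzofuran-3-yl]methanol | COc1cc([C@H]2Oc3c(OC)cc(Br)cc3[C@@H]2CO)ccc1OCC=C
F5 | step 7 | [(2S,3R)-5-bromo-7-methoxy-2-[3-methoxy-4-(prop-2-en-1-yloxy)phenyl]-2,3-dihydro-1-benzofuran-3-yl]methyl 4-(prop-2-en-1-yloxy)benzoate | COc1cc([C@H]2Oc3c(OC)cc(Br)cc3[C@@H]2COC(=O)c2ccc(OCC=C)cc2)ccc1OCC=C
F6 | step 10 | [(2S,3R)-5-bromo-2-[4-(tert-butyldimethylsilyloxy)-3-methoxyphenyl]-7-methoxy-2,3-dihydro-1-benzofuran-3-yl]methyl 4-(tert-butyldimethylsilyloxy)benzoate | COc1cc([C@H]2Oc3c(OC)cc(Br)cc3[C@@H]2COC(=O)c2ccc(O[Si](C)(C)C(C)(C)C)cc2)ccc1O[Si](C)(C)C(C)(C)C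
F7 | step 10 | [(2S,3R)-2-[4-(tert-butyldimethylsilyloxy)-3-methoxyphenyl]-5-(3-hydroxyprop-1-yn-1-yl)-7-methoxy-2,3-dihydro-1-benzofuran-3-yl]methyl 4-(tert-butyldimethylsilyloxy)benzoate | COc1cc([C@H]2Oc3c(OC)cc(C#CCO)cc3[C@@H]2COC(=O)c2ccc(O[Si](C)(C)C(C)(C)C)cc2)ccc1O[Si](C)(C)C(C)(C)C
F8 | step 10 | [(2S,3R)-2-[4-(tert-butyldimethylsilyloxy)-3-methoxyphenyl]-5-[(1Z)-3-hydroxyprop-1-en-1-yl]-7-methoxy-2,3-dihydro-1-benzofuran-3-yl]methyl 4-(tert-butyldimethylsilyloxy)benzoate | COc1cc([C@H]2Oc3c(OC)cc(/C=C\CO)cc3[C@@H]2COC(=O)c2ccc(O[Si](C)(C)C(C)(C)C)cc2)ccc1O[Si](C)(C)C(C)(C)C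
F9 | step 10 | [(2S,3R)-2-[4-(tert-butyldimethylsilyloxy)-3-methoxyphenyl]-7-methoxy-5-[(1Z)-3-oxoprop-1-en-1-yl]-2,3-dihydro-1-benzofuran-3-yl]methyl 4-(tert-butyldimethylsilyloxy)benzoate | COc1cc([C@H]2Oc3c(OC)cc(/C=C\C=O)cc3[C@@H]2COC(=O)c2ccc(O[Si](C)(C)C(C)(C)C)cc2)ccc1O[Si](C)(C)C(C)(C)C
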